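The route rests on cutting the C4–C4a bond of unit 1 (units 1 to 4 counted from the top). C4 there is a doubly benzylic methine, joined to C4a of ring A and to C8 of unit 2 and trans to the C3 hydroxyl: the imprint of an arene opening a trans-epoxide at its benzylic carbon. One operation, an epoxide–arene cyclisation in hexafluoroisopropanol, closes ring C of unit 1, sets C4 and frees the 3-hydroxyl. Its precursor is the 3,5-bis(benzyloxy)phenyl ether of a trans-epoxy alcohol carried on C8 of the perbenzylated catechin–catechin–epicatechin trimer, itself assembled from the two natural flavanols by two Lewis acid couplings.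

Key step: step 17

Remark 1: flavan numbering (O1, C2, C3, C4, C4a, C8) is used in every unit, also for the open-chain carbons that become unit 1; "erythro" means hydroxyl (or aryloxy) and epoxide oxygen on opposite sides of the zigzag chain aryl–C2–C3–C4.
Remark 2: 21 as drawn (trans-epoxide, erythro aryl ether) gives 22 by inversion at C4 alone, so both structures stand; because a Mitsunobu etherification inverts C2 and chelation-controlled reduction of the epoxy ketone gives the erythro alcohol, the carbinol is inverted (steps 14 and 15) before the phenol is introduced.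
Remark 3: the C4 ethers 7 and 10 are drawn as the 4β (3,4-cis) epimers expected from the DDQ oxidation; C4 is ionised in the following step, so this configuration is of no consequence.

Step 1
Reactants: 1 (−)-epicatechin
Product: 2 5,7,3',4'-tetra-O-benzyl-(−)-epicatechin (2R,3R; 3-OH free)
Conditions: BnBr, K2CO3, DMF, 0 °C to rt
Reagents that add atoms: benzyl bromide, BrCc1ccccc1
Why: Williamson ether synthesis in which carbonate deprotonates only the four phenols, so the secondary 3-hydroxyl stays free and C2 and C3 are not touched.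

Step 2
Reactants: 2 tetra-O-benzyl-epicatechin
Product: 3 3,5,7,3',4'-penta-O-benzyl-(−)-epicatechin
Conditions: NaH, BnBr, DMF, 0 °C to rt
Reagents that add atoms: benzyl bromide, BrCc1ccccc1
Why: Williamson ether synthesis on the sodium alkoxide of the 3-hydroxyl; with no free phenol the base cannot open ring C, so C2 and C3 keep their configuration.

Step 3
Reactants: 4 (+)-catechin
Product: 5 5,7,3',4'-tetra-O-benzyl-(+)-catechin (2R,3S; 3-OH free)
Conditions: BnBr, K2CO3, DMF, 0 °C to rt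
Reagents that add atoms: benzyl bromide, BrCc1ccccc1
Why: Williamson ether synthesis selective for the four phenols, as in step 1, with no stereocentre involved.

Step 4
Reactants: 5 tetra-O-benzyl-catechin
Product: 6 3,5,7,3',4'-penta-O-benzyl-(+)-catechin
Conditions: NaH, BnBr, DMF, 0 °C to rt
Reagents that add atoms: benzyl bromide, BrCc1ccccc1
Why: Williamson ether synthesis on the 3-alkoxide, as in step 2, with no stereocentre involved.

Step 5
Reactants: 6 penta-O-benzyl-catechin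
Product: 7 (2R,3S,4S)-4-(2-ethoxyethoxy)-3,5,7,3',4'-penta-O-benzylflavan (C4 ether of 6)
Conditions: DDQ, 2-ethoxyethanol, CH2Cl2, rt
Reagents that add atoms: 2-ethoxyethanol, CCOCCO
Why: DDQ benzylic oxidation, in which hydride is abstracted from C4 (activated by the three oxygens of ring A) and the resulting quinone-methide-type cation is trapped by the alcohol, C2 and C3 being untouched.

Step 6
Reactants: 7 C4 ether of penta-O-benzyl-catechin; 3 penta-O-benzyl-epicatechin (threefold excess)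
Product: 8 penta-O-benzyl-catechin-(4α→8)-penta-O-benzyl-epicatechin (dimer, units 3 and 4)
Conditions: TMSOTf (0.2 equiv), CH2Cl2, −78 °C; Et3N quench
Reagents that add atoms: none
Why: Lewis acid-promoted Friedel–Crafts flavan coupling, in which the C4 cation of the 2,3-trans unit is attacked by C8 of 3 (its most nucleophilic ring-A carbon) anti to the 3-benzyloxy group, which should set C4 as 4α (3,4-trans), while the excess of 3 suppresses self-condensation of 7.

Step 7
Reactants: 6 penta-O-benzyl-catechin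
Product: 9 8-bromo-3,5,7,3',4'-penta-O-benzyl-(+)-catechin
Conditions: NBS, CH2Cl2, −40 °C to rt
Reagents that add atoms: N-bromosuccinimide, BrN1C(=O)CCC1=O
Why: Electrophilic aromatic bromination at C8 of ring A, the position flanked by O1 and the 7-benzyloxy group at which benzylated flavan-3-ols are brominated selectively.

Step 8
Reactants: 9 8-bromo-penta-O-benzyl-catechin
Product: 10 (2R,3S,4S)-8-bromo-4-(2-ethoxyethoxy)-3,5,7,3',4'-penta-O-benzylflavan
Conditions: DDQ, 2-ethoxyethanol, CH2Cl2, rt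
Reagents that add atoms: 2-ethoxyethanol, CCOCCO
Why: DDQ benzylic oxidation at C4 as in step 5; the bromine on C8 does not prevent hydride abstraction and blocks the nucleophilic position of this unit for the next step.

Step 9
Reactants: 10 8-bromo C4 ether; 8 dimer (1.5 equiv)
Product: 11 8-bromo-penta-O-benzyl-catechin-(4α→8)-penta-O-benzyl-catechin-(4α→8)-penta-O-benzyl-epicatechin (trimer of units 2 to 4, bromine on C8 of unit 2)
Conditions: TMSOTf (0.2 equiv), CH2Cl2, −78 °C; Et3N quench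
Reagents that add atoms: none
Why: Lewis acid-promoted Friedel–Crafts flavan coupling as in step 6, in which the cation from 10 cannot self-condense because its C8 carries bromine and is attacked by C8 of the catechin unit of 8 anti to the 3-benzyloxy group, which should set the new C4 as 4α.

Step 10
Reactants: 11 8-bromo trimer
Product: 13 8-formyl trimer (aldehyde on C8 of unit 2 of the perbenzylated trimer), via aryllithium 12 (not isolated)
Conditions: n-BuLi, THF, −78 °C; DMF, −78 to 0 °C; H2O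
Reagents that add atoms: N,N-dimethylformamide, CN(C)C=O (formyl carbon and oxygen); n-butyllithium, [Li]CCCC (lithium of 12 only)
Why: Bromine–lithium exchange followed by formylation with DMF; exchange at the aryl bromide flanked by two oxygens should be faster at −78 °C than deprotonation of any benzylic position, and the adduct collapses to the aldehyde on work-up.

Step 11
Reactants: 13 8-formyl trimer; 14 1-[3,4-bis(benzyloxy)phenyl]ethanone
Product: 15 (E)-1-[3,4-bis(benzyloxy)phenyl]-3-(trimer-8-yl)prop-2-en-1-one (enone; the alkene carbons are the future C3 and C4 of unit 1)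
Conditions: KOH, EtOH/THF, rt to 40 °C
Reagents that add atoms: none
Why: Claisen–Schmidt condensation (crossed aldol with E1cB dehydration), in which only the methyl ketone can enolise and elimination gives the conjugated (E)-enone, benzyl ethers and interflavan bonds being inert to hydroxide.

Step 12
Reactants: 15 enone
Product: 16 [3,4-bis(benzyloxy)phenyl][(2S,3R)-3-(trimer-8-yl)oxiran-2-yl]methanone (trans-epoxy ketone)
Conditions: La(OiPr)3 (20 mol %), (R)-BINOL, Ph3P=O, t-BuOOH, 4 Å MS, THF, rt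
Reagents that add atoms: tert-butyl hydroperoxide, CC(C)(C)OO
Why: Catalytic asymmetric nucleophilic epoxidation of an enone (Weitz–Scheffer type), in which conjugate addition of the lanthanum-bound peroxide and ring closure give the trans-epoxide, and the (R)-BINOL catalyst is expected, by analogy with chalcone, to deliver oxygen to the face that gives the (2S,3R) epoxy ketone under catalyst control.

Step 13
Reactants: 16 epoxy ketone
Product: 17 (R)-[3,4-bis(benzyloxy)phenyl][(trans)-3-(trimer-8-yl)oxiran-2-yl]methanol, erythro epoxy alcohol (epoxide as in 16)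
Conditions: Zn(BH4)2, Et2O/THF, −30 °C
Reagents that add atoms: none
Why: Chelation-controlled hydride reduction, in which zinc bridges the carbonyl and epoxide oxygens and hydride adds from the face away from the C3–C4 bond, which should give the erythro alcohol with an (R) carbinol carbon.

Step 14
Reactants: 17 erythro epoxy alcohol
Product: 18 threo 4-nitrobenzoate (ester of the (S)-carbinol; epoxide as in 16)
Conditions: PPh3, DIAD (betaine preformed), 4-nitrobenzoic acid, toluene/THF, −20 to 0 °C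
Reagents that add atoms: 4-nitrobenzoic acid, O=C(O)c1ccc(cc1)[N+](=O)[O-]
Why: Mitsunobu esterification, in which SN2 displacement of the alkoxyphosphonium by the carboxylate inverts the future C2 to the threo series, the preformed betaine keeping free acid away from the acid-labile epoxide and the adjacent epoxide carbon disfavouring ionisation at C2.

Step 15
Reactants: 18 threo 4-nitrobenzoate
Product: 19 (S)-[3,4-bis(benzyloxy)phenyl][(trans)-3-(trimer-8-yl)oxiran-2-yl]methanol, threo epoxy alcohol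
Conditions: K2CO3 (0.2 equiv), MeOH/THF, 0 °C
Reagents that add atoms: none
Why: Base-catalysed transesterification (methanolysis) of the activated ester, which does not break the C2–O bond, so the threo configuration is kept, and which is too cold and too weakly basic to open or migrate the epoxide.

Step 16
Reactants: 19 threo epoxy alcohol; 20 3,5-bis(benzyloxy)phenol
Product: 21 3,5-bis(benzyloxy)phenyl ether of the trans-epoxy alcohol on C8 of unit 2 (erythro ether, C2 of the future unit 1 is R)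
Conditions: PPh3, DIAD, toluene, 0 °C to rt
Reagents that add atoms: none
Why: Mitsunobu etherification, in which the phenoxide displaces the alkoxyphosphonium by SN2 with inversion at C2 and so turns the threo alcohol into the erythro aryl ether needed for a 2,3-trans unit.

Step 17
Reactants: 21 epoxy aryl ether
Product: 22 protected tetramer (sixteen phenolic benzyl ethers, 3-O-benzyl on units 2 to 4, free 3-hydroxyl on unit 1)
Conditions: HFIP/CH2Cl2 (4:1), 2 mM, 0 °C to rt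
Reagents that add atoms: none
Why: The fluoroalcohol, a strong hydrogen-bond donor of low nucleophilicity, activates the oxirane oxygen, and the C4–O bond, already loosened by the trioxygenated ring A of unit 2 on C4, breaks as one of the two equivalent ortho carbons of the 3,5-bis(benzyloxy)phenyl ether bonds to C4 from the face opposite the oxygen; loss of a proton restores the arene and the oxygen remains on C3 as the hydroxyl. This is the intramolecular Friedel–Crafts epoxide–arene cyclisation that converts 3-arylglycidyl aryl ethers into trans-4-arylchroman-3-ols in fluorinated alcohols. Ring C of unit 1 closes in the 6-endo mode through the new C4–C4a bond, because only C4 bears an aryl group able to carry positive charge, so 5-exo attack at C3 is not expected. The one new stereocentre, C4, is set by inversion of the trans-epoxide carbon, which puts the unit-2 aryl trans to the C3 oxygen, and if the opening is more cation-like a chair-like closure with the C2 aryl, the C3 oxygen and the C4 aryl all equatorial leads to the same 2,3-trans-3,4-trans isomer. The step needs ring closure to outrun the 1,2-hydride shift from C3 to C4 (ketone formation) and intermolecular alkylation at the C6 positions, which the tethered, highly nucleophilic arene, the non-nucleophilic medium and high dilution should secure. A 4→6 isomer cannot arise, since the bond to C8 of unit 2 exists before the step and the attacking arene is symmetric.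

Step 18
Reactants: 22 protected tetramer
Product: 23 catechin-(4α→8)-catechin-(4α→8)-catechin-(4α→8)-epicatechin (CNP0236700.7)
Conditions: H2 (1 atm), Pd(OH)2 on carbon, THF/MeOH/H2O, rt
Reagents that add atoms: none
Why: Catalytic hydrogenolysis of all nineteen O-benzyl groups under neutral conditions that leave the interflavan bonds and every stereocentre untouched.

Compound list
1 | (−)-epicatechin | O[C@@H]1Cc2c(O)cc(O)cc2O[C@@H]1c1ccc(O)c(O)c1 | starting material
2 | 5,7,3',4'-tetra-O-benzyl-(−)-epicatechin | c1c(OCc3ccccc3)cc(OCc3ccccc3)c2c1O[C@H](c1ccc(OCc3ccccc3)c(OCc3ccccc3)c1)[C@H](O)C2 | intermediate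
3 | 3,5,7,3',4'-penta-O-benzyl-(−)-epicatechin | c1c(OCc3ccccc3)cc(OCc3ccccc3)c2c1O[C@H](c1ccc(OCc3ccccc3)c(OCc3ccccc3)c1)[C@H](OCc3ccccc3)C2 | intermediate
4 | (+)-catechin | O[C@H]1Cc2c(O)cc(O)cc2O[C@@H]1c1ccc(O)c(O)c1 | starting material
5 | 5,7,3',4'-tetra-O-benzyl-(+)-catechin | c1c(OCc3ccccc3)cc(OCc3ccccc3)c2c1O[C@H](c1ccc(OCc3ccccc3)c(OCc3ccccc3)c1)[C@@H](O)C2 | intermediate
6 | 3,5,7,3',4'-penta-O-benzyl-(+)-catechin | c1c(OCc3ccccc3)cc(OCc3ccccc3)c2c1O[C@H](c1ccc(OCc3ccccc3)c(OCc3ccccc3)c1)[C@@H](OCc3ccccc3)C2 | intermediate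
7 | (2R,3S,4S)-4-(2-ethoxyethoxy)-3,5,7,3',4'-penta-O-benzylflavan | c1c(OCc3ccccc3)cc(OCc3ccccc3)c2c1O[C@H](c1ccc(OCc3ccccc3)c(OCc3ccccc3)c1)[C@@H](OCc3ccccc3)[C@H]2OCCOCC | intermediate
8 | penta-O-benzyl-catechin-(4α→8)-penta-O-benzyl-epicatechin | c1c(OCc3ccccc3)cc(OCc3ccccc3)c2c1O[C@H](c1ccc(OCc3ccccc3)c(OCc3ccccc3)c1)[C@@H](OCc3ccccc3)[C@@H]2c1c(OCc3ccccc3)cc(OCc3ccccc3)c2c1O[C@H](c1ccc(OCc3ccccc3)c(OCc3ccccc3)c1)[C@H](OCc3ccccc3)C2 | intermediate
9 | 8-bromo-3,5,7,3',4'-penta-O-benzyl-(+)-catechin | Brc1c(OCc3ccccc3)cc(OCc3ccccc3)c2c1O[C@H](c1ccc(OCc3ccccc3)c(OCc3ccccc3)c1)[C@@H](OCc3ccccc3)C2 | intermediate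
10 | (2R,3S,4S)-8-bromo-4-(2-ethoxyethoxy)-3,5,7,3',4'-penta-O-benzylflavan | Brc1c(OCc3ccccc3)cc(OCc3ccccc3)c2c1O[C@H](c1ccc(OCc3ccccc3)c(OCc3ccccc3)c1)[C@@H](OCc3ccccc3)[C@H]2OCCOCC | intermediate
11 | 8-bromo trimer (perbenzylated catechin-(4α→8)-catechin-(4α→8)-epicatechin, Br on C8 of unit 2) | Brc1c(OCc3ccccc3)cc(OCc3ccccc3)c2c1O[C@H](c1ccc(OCc3ccccc3)c(OCc3ccccc3)c1)[C@@H](OCc3ccccc3)[C@@H]2c1c(OCc3ccccc3)cc(OCc3ccccc3)c2c1O[C@H](c1ccc(OCc3ccccc3)c(OCc3ccccc3)c1)[C@@H](OCc3ccccc3)[C@@H]2c1c(OCc3ccccc3)cc(OCc3ccccc3)c2c1O[C@H](c1ccc(OCc3ccccc3)c(OCc3ccccc3)c1)[C@H](OCc3ccccc3)C2 | intermediate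
12 | 8-lithio trimer (aryllithium) | [Li]c1c(OCc3ccccc3)cc(OCc3ccccc3)c2c1O[C@H](c1ccc(OCc3ccccc3)c(OCc3ccccc3)c1)[C@@H](OCc3ccccc3)[C@@H]2c1c(OCc3ccccc3)cc(OCc3ccccc3)c2c1O[C@H](c1ccc(OCc3ccccc3)c(OCc3ccccc3)c1)[C@@H](OCc3ccccc3)[C@@H]2c1c(OCc3ccccc3)cc(OCc3ccccc3)c2c1O[C@H](c1ccc(OCc3ccccc3)c(OCc3ccccc3)c1)[C@H](OCc3ccccc3)C2 | intermediate
13 | 8-formyl trimer | O=Cc1c(OCc3ccccc3)cc(OCc3ccccc3)c2c1O[C@H](c1ccc(OCc3ccccc3)c(OCc3ccccc3)c1)[C@@H](OCc3ccccc3)[C@@H]2c1c(OCc3ccccc3)cc(OCc3ccccc3)c2c1O[C@H](c1ccc(OCc3ccccc3)c(OCc3ccccc3)c1)[C@@H](OCc3ccccc3)[C@@H]2c1c(OCc3ccccc3)cc(OCc3ccccc3)c2c1O[C@H](c1ccc(OCc3ccccc3)c(OCc3ccccc3)c1)[C@H](OCc3ccccc3)C2 | intermediate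
14 | 1-[3,4-bis(benzyloxy)phenyl]ethanone | CC(=O)c1ccc(OCc2ccccc2)c(OCc2ccccc2)c1 | starting material
15 | (E)-enone on C8 of unit 2 | O=C(c1ccc(OCc3ccccc3)c(OCc3ccccc3)c1)/C=C/c1c(OCc3ccccc3)cc(OCc3ccccc3)c2c1O[C@H](c1ccc(OCc3ccccc3)c(OCc3ccccc3)c1)[C@@H](OCc3ccccc3)[C@@H]2c1c(OCc3ccccc3)cc(OCc3ccccc3)c2c1O[C@H](c1ccc(OCc3ccccc3)c(OCc3ccccc3)c1)[C@@H](OCc3ccccc3)[C@@H]2c1c(OCc3ccccc3)cc(OCc3ccccc3)c2c1O[C@H](c1ccc(OCc3ccccc3)c(OCc3ccccc3)c1)[C@H](OCc3ccccc3)C2 | intermediate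
16 | (2S,3R)-trans-epoxy ketone | O=C(c1ccc(OCc3ccccc3)c(OCc3ccccc3)c1)[C@H]4O[C@@H]4c1c(OCc3ccccc3)cc(OCc3ccccc3)c2c1O[C@H](c1ccc(OCc3ccccc3)c(OCc3ccccc3)c1)[C@@H](OCc3ccccc3)[C@@H]2c1c(OCc3ccccc3)cc(OCc3ccccc3)c2c1O[C@H](c1ccc(OCc3ccccc3)c(OCc3ccccc3)c1)[C@@H](OCc3ccccc3)[C@@H]2c1c(OCc3ccccc3)cc(OCc3ccccc3)c2c1O[C@H](c1ccc(OCc3ccccc3)c(OCc3ccccc3)c1)[C@H](OCc3ccccc3)C2 | intermediate
17 | erythro epoxy alcohol, (R)-carbinol | O[C@H](c1ccc(OCc3ccccc3)c(OCc3ccccc3)c1)[C@H]4O[C@@H]4c1c(OCc3ccccc3)cc(OCc3ccccc3)c2c1O[C@H](c1ccc(OCc3ccccc3)c(OCc3ccccc3)c1)[C@@H](OCc3ccccc3)[C@@H]2c1c(OCc3ccccc3)cc(OCc3ccccc3)c2c1O[C@H](c1ccc(OCc3ccccc3)c(OCc3ccccc3)c1)[C@@H](OCc3ccccc3)[C@@H]2c1c(OCc3ccccc3)cc(OCc3ccccc3)c2c1O[C@H](c1ccc(OCc3ccccc3)c(OCc3ccccc3)c1)[C@H](OCc3ccccc3)C2 | intermediate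
18 | threo 4-nitrobenzoate, (S)-carbinol ester | O=C(c1ccc(cc1)[N+](=O)[O-])O[C@@H](c1ccc(OCc3ccccc3)c(OCc3ccccc3)c1)[C@H]4O[C@@H]4c1c(OCc3ccccc3)cc(OCc3ccccc3)c2c1O[C@H](c1ccc(OCc3ccccc3)c(OCc3ccccc3)c1)[C@@H](OCc3ccccc3)[C@@H]2c1c(OCc3ccccc3)cc(OCc3ccccc3)c2c1O[C@H](c1ccc(OCc3ccccc3)c(OCc3ccccc3)c1)[C@@H](OCc3ccccc3)[C@@H]2c1c(OCc3ccccc3)cc(OCc3ccccc3)c2c1O[C@H](c1ccc(OCc3ccccc3)c(OCc3ccccc3)c1)[C@H](OCc3ccccc3)C2 | intermediate
19 | threo epoxy alcohol, (S)-carbinol | O[C@@H](c1ccc(OCc3ccccc3)c(OCc3ccccc3)c1)[C@H]4O[C@@H]4c1c(OCc3ccccc3)cc(OCc3ccccc3)c2c1O[C@H](c1ccc(OCc3ccccc3)c(OCc3ccccc3)c1)[C@@H](OCc3ccccc3)[C@@H]2c1c(OCc3ccccc3)cc(OCc3ccccc3)c2c1O[C@H](c1ccc(OCc3ccccc3)c(OCc3ccccc3)c1)[C@@H](OCc3ccccc3)[C@@H]2c1c(OCc3ccccc3)cc(OCc3ccccc3)c2c1O[C@H](c1ccc(OCc3ccccc3)c(OCc3ccccc3)c1)[C@H](OCc3ccccc3)C2 | intermediate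
20 | 3,5-bis(benzyloxy)phenol | Oc1cc(OCc2ccccc2)cc(OCc2ccccc2)c1 | starting material
21 | erythro 3,5-bis(benzyloxy)phenyl ether of the trans-epoxy alcohol (cyclisation precursor) | c1ccccc1COc1cc(OCc3ccccc3)cc(c1)O[C@H](c1ccc(OCc3ccccc3)c(OCc3ccccc3)c1)[C@H]4O[C@@H]4c1c(OCc3ccccc3)cc(OCc3ccccc3)c2c1O[C@H](c1ccc(OCc3ccccc3)c(OCc3ccccc3)c1)[C@@H](OCc3ccccc3)[C@@H]2c1c(OCc3ccccc3)cc(OCc3ccccc3)c2c1O[C@H](c1ccc(OCc3ccccc3)c(OCc3ccccc3)c1)[C@@H](OCc3ccccc3)[C@@H]2c1c(OCc3ccccc3)cc(OCc3ccccc3)c2c1O[C@H](c1ccc(OCc3ccccc3)c(OCc3ccccc3)c1)[C@H](OCc3ccccc3)C2 | intermediate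
22 | protected tetramer (free 3-OH on unit 1) | c1ccccc1COc1cc(OCc3ccccc3)c2c(c1)O[C@H](c1ccc(OCc3ccccc3)c(OCc3ccccc3)c1)[C@@H](O)[C@@H]2c1c(OCc3ccccc3)cc(OCc3ccccc3)c2c1O[C@H](c1ccc(OCc3ccccc3)c(OCc3ccccc3)c1)[C@@H](OCc3ccccc3)[C@@H]2c1c(OCc3ccccc3)cc(OCc3ccccc3)c2c1O[C@H](c1ccc(OCc3ccccc3)c(OCc3ccccc3)c1)[C@@H](OCc3ccccc3)[C@@H]2c1c(OCc3ccccc3)cc(OCc3ccccc3)c2c1O[C@H](c1ccc(OCc3ccccc3)c(OCc3ccccc3)c1)[C@H](OCc3ccccc3)C2 | intermediate
23 | catechin-(4α→8)-catechin-(4α→8)-catechin-(4α→8)-epicatechin (CNP0236700.7) | Oc1cc(O)c2c(c1)O[C@H](c1ccc(O)c(O)c1)[C@@H](O)[C@@H]2c1c(O)cc(O)c2c1O[C@H](c1ccc(O)c(O)c1)[C@@H](O)[C@@H]2c1c(O)cc(O)c2c1O[C@H](c1ccc(O)c(O)c1)[C@@H](O)[C@@H]2c1c(O)cc(O)c2c1O[C@H](c1ccc(O)c(O)c1)[C@H](O)C2 | target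

Total step count: 18. Longest linear sequence: 14 steps (4 → 5 → 6 → 9 → 10 → 11 → 13 → 15 → 16 → 17 → 18 → 19 → 21 → 22 → 23).

Steps most likely to fail

Step 17. The opened epoxide may be diverted into a 1,2-hydride shift to the C3 ketone, or a long-lived benzylic cation may erode control at C4. Fallback: unit 1 is brought in intact from catechin. Setting out from 11, bromine–lithium exchange (n-BuLi, THF, −78 °C, through 12) and quenching with methanol give the C8–H perbenzylated trimer F1. Setting out from 5, DDQ and 2-ethoxyethanol give (2R,3S,4S)-4-(2-ethoxyethoxy)-5,7,3',4'-tetra-O-benzylflavan-3-ol F2. F2 is added slowly to an excess of F1 with TMSOTf in CH2Cl2 at −78 °C. Attack of C8 of unit 2 on the C4 cation anti to the 3-hydroxyl should give 22, where the route is rejoined.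

Step 12. The hindered, donor-substituted β-carbon may not turn over, or facial selectivity may be poor on this large chiral substrate. Fallback: stereocontrol is moved to a hydroxyl-directed epoxidation. Setting out from 15, Luche reduction (NaBH4, CeCl3·7H2O, MeOH/THF, −40 °C) gives the (S)-allylic alcohol F3 together with its (R)-carbinol epimer F4. Sharpless epoxidation under kinetic-resolution conditions (Ti(OiPr)4, D-(−)-diisopropyl tartrate, t-BuOOH, 4 Å MS, CH2Cl2, −20 °C) should epoxidise the matched epimer F3 on the face that gives the erythro trans-epoxy alcohol. The route is rejoined at 17, and steps 12 and 13 are then not needed. F4 is left behind and returned to 15 with MnO2.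

Step 16. The alkoxyphosphonium at the electron-rich benzylic carbon may ionise and erode the inversion, or the epoxide may open during the slow etherification. Fallback: the aryl–oxygen bond is formed instead, with retention at C2. Commercial (3,5-bis(benzyloxy)phenyl)boronic acid is converted with KHF2 into potassium [3,5-bis(benzyloxy)phenyl]trifluoroborate F5. Setting out from the erythro alcohol 17, a copper-catalysed Chan–Lam-type oxidative etherification with F5 (Cu(OAc)2·H2O, DMAP, 4 Å MS, O2, CH2Cl2, rt) should arylate the hydroxyl without touching the C2–O bond. The route is rejoined at 21, and steps 14 and 15 are then not needed.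

Further compounds
F1 | step 17 | C8–H perbenzylated trimer, penta-O-benzyl-catechin-(4α→8)-penta-O-benzyl-catechin-(4α→8)-penta-O-benzyl-epicatechin | c1c(OCc3ccccc3)cc(OCc3ccccc3)c2c1O[C@H](c1ccc(OCc3ccccc3)c(OCc3ccccc3)c1)[C@@H](OCc3ccccc3)[C@@H]2c1c(OCc3ccccc3)cc(OCc3ccccc3)c2c1O[C@H](c1ccc(OCc3ccccc3)c(OCc3ccccc3)c1)[C@@H](OCc3ccccc3)[C@@H]2c1c(OCc3ccccc3)cc(OCc3ccccc3)c2c1O[C@H](c1ccc(OCc3ccccc3)c(OCc3ccccc3)c1)[C@H](OCc3ccccc3)C2
F2 | step 17 | (2R,3S,4S)-4-(2-ethoxyethoxy)-5,7,3',4'-tetra-O-benzylflavan-3-ol | c1c(OCc3ccccc3)cc(OCc3ccccc3)c2c1O[C@H](c1ccc(OCc3ccccc3)c(OCc3ccccc3)c1)[C@@H](O)[C@H]2OCCOCC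
F3 | step 12 | (S,E)-1-[3,4-bis(benzyloxy)phenyl]-3-(trimer-8-yl)prop-2-en-1-ol | O[C@H](c1ccc(OCc3ccccc3)c(OCc3ccccc3)c1)/C=C/c1c(OCc3ccccc3)cc(OCc3ccccc3)c2c1O[C@H](c1ccc(OCc3ccccc3)c(OCc3ccccc3)c1)[C@@H](OCc3ccccc3)[C@@H]2c1c(OCc3ccccc3)cc(OCc3ccccc3)c2c1O[C@H](c1ccc(OCc3ccccc3)c(OCc3ccccc3)c1)[C@@H](OCc3ccccc3)[C@@H]2c1c(OCc3ccccc3)cc(OCc3ccccc3)c2c1O[C@H](c1ccc(OCc3ccccc3)c(OCc3ccccc3)c1)[C@H](OCc3ccccc3)C2
F4 | step 12 | (R,E)-1-[3,4-bis(benzyloxy)phenyl]-3-(trimer-8-yl)prop-2-en-1-ol | O[C@@H](c1ccc(OCc3ccccc3)c(OCc3ccccc3)c1)/C=C/c1c(OCc3ccccc3)cc(OCc3ccccc3)c2c1O[C@H](c1ccc(OCc3ccccc3)c(OCc3ccccc3)c1)[C@@H](OCc3ccccc3)[C@@H]2c1c(OCc3ccccc3)cc(OCc3ccccc3)c2c1O[C@H](c1ccc(OCc3ccccc3)c(OCc3ccccc3)c1)[C@@H](OCc3ccccc3)[C@@H]2c1c(OCc3ccccc3)cc(OCc3ccccc3)c2c1O[C@H](c1ccc(OCc3ccccc3)c(OCc3ccccc3)c1)[C@H](OCc3ccccc3)C2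
F5 | step 16 | potassium [3,5-bis(benzyloxy)phenyl]trifluoroborate | [K+].F[B-](F)(F)c1cc(OCc2ccccc2)cc(OCc2ccccc2)c1
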